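The closed, stirred vessel holds the charges below at constant volume and temperature, and I counted every amount as a fraction of the first end groups charged.

first end groups 1.5 M; second end groups 1.47 M; protic impurity 0.150 M; time 5.0 min

- which holds at 5.0 min: what has brought the reaction to rest, or that it has not come to rest (forward and back rates have come level / all of the first end groups has reacted / it is still moving / the second end groups has run out first)
- share of the first end groups used up at 5.0 min
- links at 5.0 min, in percent of the first end groups charged
- rings at 5.0 min, in percent of the first end groups charged

- a species is counted by the first end groups in it: one side product counts as two
- the reaction counts as stopped when no species that holds the first end groups changes by six tenths of a point or more over the second half of the time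
- run time (flask): 5.0 min

    second end groups + protic impurity → quenched reagent (k1 = 7.6 M⁻¹ s⁻¹)
    first end groups + second end groups → rings, rate k2*[first end groups] as long as [second end groups] is above zero (k2 = 0.092 s⁻¹)
    first end groups + links → side product (k3 = 0.20 M⁻¹ s⁻¹)
    first end groups + second end groups → links (k4 = 0.071 M⁻¹ s⁻¹)
    links ⇌ isomer of the product (K5 = 0.30, k5 = 0.083 s⁻¹)

In the first instants, with second end groups as charged, the protic impurity had a half-life of 0.0620 s, shorter than the 7.53 s of first end groups by ring closure. So I took its whole charge off the second end groups, which left them at 88.0%, a gap of 12.0% below the first end groups.

In the middle, ring closure and link formation both went with the first end groups, so the first end groups cancelled from the ratio of the two rates, and that ratio followed the second end groups. A reacting second end group entered a ring with chance c/(c+b), where b is the fraction remaining and c is the crossover level, the b at which both steps run equally, here 0.864. Summed over the run, rings = c·ln[(c+b at start)/(c+b at end)]; the side step takes no second end groups, so it does not enter this sum.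

I reckoned in two rounds. With b at end set to zero, my first round gave rings of 60.7% and links made of 27.3%. Each side product takes one more first end group, so the gap closes once side events reach 12.0%. I assumed first end groups at half their charge on average, which gave the side step an estimated share 64.4% of the links against the forward step to the isomer, and so an estimated 17.6% of side events, more than the gap. So I expected the first end groups to be the limiting reagent, leaving 5.59% of second end groups.

Put back in, this gave rings of 55.3%. At the end, links and isomer had time to level, since the forward half-life of 0.14 min is short against 5.0 min, and I expected links of 7.35%.

The forecast said all of the first end groups has reacted, with conversion 100%, links 7.9% and rings 58%, on the ground that “side-product formation uses extra first end groups and closes that gap”. Its rings stand above mine.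

The simulation gave all of the first end groups has reacted, conversion 100%, links 8.30% and rings 56.3%, so the forecast held.

In this flask, side product stood at 32.9% after 5.00 min, which is 16.4% of side events, more than the gap of 12.0%, and the 4.6% of their own charge left of second end groups gives rings of 56.3% by the crossover rule. In the neighbour flask with 0.38 M of protic impurity, second end groups stood at 72.7% of the first end groups charged once that impurity was taken off, and ended at 0%, so the same 0.864 gives rings of 52.7%; that neighbour flask ended with rings at 52.6% and 7.3% of first end groups left.

The rate constants come from no measurement; the rest is arithmetic.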